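## Retrosynthetic overview

1. Target 26 is cut at the C7–O ester bond into the ketol 17 and the aroyl chloride 23, which takes five steps from methyl orsellinate 18.
2. Feature used: in ring B (C4a, C5, C6, C7, C8, C8a) the only stereocentre, C7, is a tertiary carbinol between the C6 and C8 carbonyls. C7–C8 is therefore an acyloin bond joining a formyl carbon (C8, on C8a of pyran ring A: O2, C1, C8a, C4a, C4, C3) to a methyl ketone carbon (C7).
3. Cutting C7–C8 opens ring B to the flat, achiral pyranylidene keto-aldehyde 16. In the forward sense a chiral triazolylidene closes ring B and sets 7R in one step.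
4. The C4a=C5–C6(=O) arm of 16 comes from acetylide addition to the C4a carbonyl of the masked 3-formyl-4-pyranone 10, followed by Meyer–Schuster rearrangement. A ketone enolate would attack the formyl group or C1 instead.
5. Ring A is made first, from acylketene 7 (dioxinone 1 plus acetaldehyde 2) and 3-(dimethylamino)acrolein 6. The order is ring A, ring B, then esterification.

Key step: step 8

Assumption: the (5aR,10bS) antipode of the aminoindanol-derived triazolium salt is taken to deliver 7R; if a trial run shows the opposite sense, the equally available (5aS,10bR) salt is used under the same conditions.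

## Route

Step 1
Reactants: 1 2,2,6-trimethyl-4H-1,3-dioxin-4-one; 2 acetaldehyde
Product: 3 6-(2-hydroxypropyl)-2,2-dimethyl-4H-1,3-dioxin-4-one (racemic)
Conditions: LiN(iPr)2, THF, −78 °C; then 2, −78 °C; AcOH quench
Reagents that add atoms: none
Why: Vinylogous aldol addition, in which the amide base removes a proton from the C6 methyl group of 1 and the extended enolate attacks acetaldehyde through its γ-carbon; the new carbinol centre is racemic and is erased in step 2.

Step 2
Reactants: 3 6-(2-hydroxypropyl)-2,2-dimethyl-4H-1,3-dioxin-4-one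
Product: 5 2,2-dimethyl-6-[(E)-prop-1-enyl]-4H-1,3-dioxin-4-one, via mesylate 4 (not isolated)
Conditions: MsCl, Et3N, CH2Cl2, 0 °C; then DBU, 0 °C to rt
Reagents that add atoms: none
Why: Mesylation followed by E1cB elimination, in which the ring-side CH2 is vinylogously acidic, so DBU expels mesylate and the conjugated, thermodynamically preferred E-propenyl group should result.

Step 3
Reactants: 5 2,2-dimethyl-6-[(E)-prop-1-enyl]-4H-1,3-dioxin-4-one; 6 (E)-3-(dimethylamino)acrolein
Product: 9 4-oxo-6-[(E)-prop-1-enyl]-4H-pyran-3-carbaldehyde, via acylketene 7 (not isolated), via C-acylated enaminal 8 (not isolated)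
Conditions: slow addition of 5 to 6, PhMe, 110 °C; then CF3CO2H, rt
Reagents that add atoms: none
Why: Retro-hetero-Diels–Alder loss of acetone gives acylketene 7, whose ketene carbon is attacked by the nucleophilic α-carbon of the push–pull enamine 6 (acylketene–enamine γ-pyranone synthesis), and acid then lets the enol oxygen of 8 displace protonated dimethylamine by addition–elimination, so that no free amine can consume 7 or open ring A.

Step 4
Reactants: 9 4-oxo-6-[(E)-prop-1-enyl]-4H-pyran-3-carbaldehyde
Product: 10 3-(dimethoxymethyl)-6-[(E)-prop-1-enyl]-4H-pyran-4-one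
Conditions: HC(OMe)3, MeOH, cat. TsOH·H2O, rt; Et3N quench
Reagents that add atoms: trimethyl orthoformate, COC(OC)OC
Why: Acid-catalysed acetalisation with an orthoester as water scavenger masks the aldehyde, which would otherwise outcompete the weakly electrophilic ring carbonyl in step 6, and removing the formyl acceptor also makes the ring CH next to oxygen less electrophilic.

Step 5
Reactants: 11 3,3-dimethoxybutan-2-one
Product: 13 3,3-dimethoxybut-1-yne, via enol phosphate 12 (not isolated)
Conditions: LiN(iPr)2 (1.1 equiv), THF, −78 °C; ClP(O)(OEt)2; LiN(iPr)2 (2.3 equiv), −78 °C to rt; H2O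
Reagents that add atoms: none
Why: Methyl ketone to terminal alkyne conversion by enol phosphate formation and base-induced β-elimination, which is regiochemically unambiguous because the other α-carbon of 11 is the quaternary ketal carbon.

Step 6
Reactants: 10 3-(dimethoxymethyl)-6-[(E)-prop-1-enyl]-4H-pyran-4-one; 13 3,3-dimethoxybut-1-yne
Product: 14 3-(dimethoxymethyl)-4-(3,3-dimethoxybut-1-ynyl)-6-[(E)-prop-1-enyl]-4H-pyran-4-ol (racemic, used crude)
Conditions: 13, n-BuLi, THF, −78 °C; then 10, −78 to −20 °C; H2O
Reagents that add atoms: none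
Why: Irreversible 1,2-addition of a hard, slim lithium acetylide to a vinylogous ester carbonyl (the addition half of a Stork–Danheiser transposition, as organolithium and Grignard reagents add to C4 of 4-pyranones) forms C4a–C5; the carbinol centre is racemic and vanishes in step 7.

Step 7
Reactants: 14 3-(dimethoxymethyl)-4-(3,3-dimethoxybut-1-ynyl)-6-[(E)-prop-1-enyl]-4H-pyran-4-ol
Product: 16 (4Z)-4-(2,3-dioxobutylidene)-6-[(E)-prop-1-enyl]-4H-pyran-3-carbaldehyde, via bis-acetal ketone 15 (not isolated)
Conditions: CF3CO2H, H2O, THF, 0 °C to rt; used promptly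
Reagents that add atoms: water, O
Why: Meyer–Schuster rearrangement followed by acetal hydrolysis, in which acid ionises the doubly vinylic propargylic carbinol to a 4-alkynylpyrylium ion, water adds at the distal alkyne carbon (the future C6; a Rupe pathway is excluded because the carbinol carbon has no β-hydrogen) and tautomerisation gives the push–pull enone 15, whose dimethyl acetals at C7 and C8 then hydrolyse in the same medium, the C4a=C5 geometry being of no consequence because this bond rotates easily.

Step 8
Reactants: 16 (4Z)-4-(2,3-dioxobutylidene)-6-[(E)-prop-1-enyl]-4H-pyran-3-carbaldehyde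
Product: 17 (7R)-7-hydroxy-7-methyl-3-[(E)-prop-1-enyl]-6H-isochromene-6,8(7H)-dione
Conditions: (5aR,10bS)-2-(pentafluorophenyl)-5a,10b-dihydro-4H,6H-indeno[2,1-b][1,2,4]triazolo[4,3-d][1,4]oxazin-2-ium tetrafluoroborate (15 mol %), iPr2NEt (15 mol %), PhMe, 4 Å molecular sieves, Ar, rt
Reagents that add atoms: none
Why: Proposed new method: iPr2NEt frees the triazolylidene, which adds to the C8 formyl carbon; proton transfer gives the nucleophilic hydroxy-enamine, whose C8 carbon attacks the C7 ketone, and collapse of the C8 alkoxide releases the carbene and the ketol 17. The closest known reaction type is the triazolium-catalysed enantioselective intramolecular crossed aldehyde–ketone benzoin that closes six-membered α-hydroxy ketones with a tertiary carbinol, but a β-oxygenated enal (vinylogous formate) as donor and a 1,2-diketone as acceptor have not been shown. Ring B (C8, C8a, C4a, C5, C6, C7) closes in the 6-exo-trig mode, and only the Z rotamer of 16 can reach this geometry, which is replenished by easy rotation about the push–pull C4a=C5 bond. C7 is set by the catalyst: the indane wall of the aminoindanol backbone blocks one face of the planar hydroxy-enamine, the enol O–H binds the C7 carbonyl oxygen, and the ketone therefore meets C8 with a single face. Attack at C7 rather than C6 is secured by the substrate, because C6 is a vinylogous ester carbonyl fed by O2 through C3=C4 and through C1=C8a and its attack would give a strained five-membered ring, whereas C7 is a methyl ketone activated by the neighbouring carbonyl. Acyl-anion rather than homoenolate reactivity at C1 is favoured by the electron-poor N-C6F5 carbene, by the α-branching at C8a and by the proximity of C7, and the weak base keeps enolisation of the C7 acetyl group low.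

Step 9
Reactants: 18 methyl 2,4-dihydroxy-6-methylbenzoate (methyl orsellinate)
Product: 19 methyl 4-[(tert-butyldimethylsilyl)oxy]-2-hydroxy-6-methylbenzoate
Conditions: TBSCl (1.05 equiv), imidazole, CH2Cl2, 0 °C
Reagents that add atoms: tert-butyldimethylsilyl chloride, CC(C)(C)[Si](C)(C)Cl
Why: Selective O-silylation, because the C2 hydroxyl is tied up in a hydrogen bond to the ester carbonyl and is flanked by it, so the free C4 phenol should react first.

Step 10
Reactants: 19 methyl 4-[(tert-butyldimethylsilyl)oxy]-2-hydroxy-6-methylbenzoate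
Product: 20 methyl 4-[(tert-butyldimethylsilyl)oxy]-2-methoxy-6-methylbenzoate
Conditions: MeOH, PPh3, DIAD, THF, 0 °C to rt
Reagents that add atoms: methanol, CO
Why: Mitsunobu etherification of the remaining acidic phenol with methanol runs under neutral conditions, so the aryl silyl ether is neither cleaved nor transferred and only O2 is methylated.

Step 11
Reactants: 20 methyl 4-[(tert-butyldimethylsilyl)oxy]-2-methoxy-6-methylbenzoate
Product: 21 4-hydroxy-2-methoxy-6-methylbenzoic acid
Conditions: KOH, DMSO–H2O, 90 °C; then aq. HCl, 0 °C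
Reagents that add atoms: potassium hydroxide, [K+].[OH-]
Why: Forcing saponification of the di-ortho-substituted benzoate needs hot hydroxide, which also removes the aryl silyl ether once it has served as regiochemical placeholder, and cold acidification avoids decarboxylation of the electron-rich acid.

Step 12
Reactants: 21 4-hydroxy-2-methoxy-6-methylbenzoic acid
Product: 22 tert-butyldimethylsilyl 4-[(tert-butyldimethylsilyl)oxy]-2-methoxy-6-methylbenzoate
Conditions: TBSCl (2.5 equiv), imidazole, DMF, rt
Reagents that add atoms: tert-butyldimethylsilyl chloride, CC(C)(C)[Si](C)(C)Cl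
Why: Exhaustive imidazole-promoted silylation converts the phenol into the silyl ether and the acid into the silyl ester in one operation.

Step 13
Reactants: 22 tert-butyldimethylsilyl 4-[(tert-butyldimethylsilyl)oxy]-2-methoxy-6-methylbenzoate
Product: 23 4-[(tert-butyldimethylsilyl)oxy]-2-methoxy-6-methylbenzoyl chloride
Conditions: (COCl)2, cat. DMF, CH2Cl2, 0 °C to rt; concentrated and used directly
Reagents that add atoms: oxalyl chloride, O=C(Cl)C(=O)Cl
Why: Silyl ester to acid chloride exchange through the chloroiminium species from DMF and oxalyl chloride proceeds without release of HCl, so the aryl silyl ether should survive.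

Step 14
Reactants: 17 (7R)-7-hydroxy-7-methyl-3-[(E)-prop-1-enyl]-6H-isochromene-6,8(7H)-dione; 23 4-[(tert-butyldimethylsilyl)oxy]-2-methoxy-6-methylbenzoyl chloride
Product: 25 (7R)-7-methyl-6,8-dioxo-3-[(E)-prop-1-enyl]-7,8-dihydro-6H-isochromen-7-yl 4-[(tert-butyldimethylsilyl)oxy]-2-methoxy-6-methylbenzoate, via aroyl triflate 24 (not isolated)
Conditions: AgOSO2CF3, 2,6-di-tert-butyl-4-methylpyridine, CH2Cl2, −40 °C to rt
Reagents that add atoms: none
Why: Silver-assisted acylation, in which chloride abstraction from the electron-rich di-ortho-substituted aroyl chloride gives the aroyl triflate in equilibrium with a linear acylium ion that escapes the steric block of addition–elimination and is captured by the hindered tertiary C7 hydroxyl without strong base, and the C7–O bond is untouched so 7R is retained.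

Step 15
Reactants: 25 (7R)-7-methyl-6,8-dioxo-3-[(E)-prop-1-enyl]-7,8-dihydro-6H-isochromen-7-yl 4-[(tert-butyldimethylsilyl)oxy]-2-methoxy-6-methylbenzoate
Product: 26 (7R)-7-methyl-6,8-dioxo-3-[(E)-prop-1-enyl]-7,8-dihydro-6H-isochromen-7-yl 4-hydroxy-2-methoxy-6-methylbenzoate (target)
Conditions: HF·pyridine, THF, 0 °C
Reagents that add atoms: none
Why: Fluoride-driven cleavage of the aryl silyl ether in a buffered, weakly acidic medium should leave the C7 ester, ring A (which is sensitive to amines and strong base) and the quaternary stereocentre untouched.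

## Compound list

1 | 2,2,6-trimethyl-4H-1,3-dioxin-4-one | CC1=CC(=O)OC(C)(C)O1 | starting material
2 | acetaldehyde | CC=O | starting material
3 | 6-(2-hydroxypropyl)-2,2-dimethyl-4H-1,3-dioxin-4-one (racemic) | CC(O)CC1=CC(=O)OC(C)(C)O1 | intermediate
4 | 1-(2,2-dimethyl-4-oxo-4H-1,3-dioxin-6-yl)propan-2-yl methanesulfonate (not isolated) | CC(OS(C)(=O)=O)CC1=CC(=O)OC(C)(C)O1 | intermediate
5 | 2,2-dimethyl-6-[(E)-prop-1-enyl]-4H-1,3-dioxin-4-one | C/C=C/C1=CC(=O)OC(C)(C)O1 | intermediate
6 | (E)-3-(dimethylamino)acrolein | CN(C)/C=C/C=O | starting material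
7 | (4E)-3-oxohexa-1,4-dien-1-one, acylketene (not isolated) | C/C=C/C(=O)C=C=O | intermediate
8 | (6E)-2-[(dimethylamino)methylidene]-3,5-dioxooct-6-enal (not isolated) | CN(C)C=C(C=O)C(=O)CC(=O)/C=C/C | intermediate
9 | 4-oxo-6-[(E)-prop-1-enyl]-4H-pyran-3-carbaldehyde | C/C=C/C1=CC(=O)C(C=O)=CO1 | intermediate
10 | 3-(dimethoxymethyl)-6-[(E)-prop-1-enyl]-4H-pyran-4-one | C/C=C/C1=CC(=O)C(C(OC)OC)=CO1 | intermediate
11 | 3,3-dimethoxybutan-2-one | CC(=O)C(C)(OC)OC | starting material
12 | 3,3-dimethoxybut-1-en-2-yl diethyl phosphate (not isolated) | C=C(OP(=O)(OCC)OCC)C(C)(OC)OC | intermediate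
13 | 3,3-dimethoxybut-1-yne | C#CC(C)(OC)OC | intermediate
14 | 3-(dimethoxymethyl)-4-(3,3-dimethoxybut-1-ynyl)-6-[(E)-prop-1-enyl]-4H-pyran-4-ol (racemic) | C/C=C/C1=CC(O)(C#CC(C)(OC)OC)C(C(OC)OC)=CO1 | intermediate
15 | (1Z)-1-{3-(dimethoxymethyl)-6-[(E)-prop-1-enyl]-4H-pyran-4-ylidene}-3,3-dimethoxybutan-2-one (not isolated) | C/C=C/C1=C/C(=C/C(=O)C(C)(OC)OC)C(C(OC)OC)=CO1 | intermediate
16 | (4Z)-4-(2,3-dioxobutylidene)-6-[(E)-prop-1-enyl]-4H-pyran-3-carbaldehyde | C/C=C/C1=C/C(=C/C(=O)C(C)=O)C(C=O)=CO1 | intermediate
17 | (7R)-7-hydroxy-7-methyl-3-[(E)-prop-1-enyl]-6H-isochromene-6,8(7H)-dione | C/C=C/C1=CC2=CC(=O)[C@@](C)(O)C(=O)C2=CO1 | intermediate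
18 | methyl 2,4-dihydroxy-6-methylbenzoate | COC(=O)c1c(C)cc(O)cc1O | starting material
19 | methyl 4-[(tert-butyldimethylsilyl)oxy]-2-hydroxy-6-methylbenzoate | COC(=O)c1c(C)cc(O[Si](C)(C)C(C)(C)C)cc1O | intermediate
20 | methyl 4-[(tert-butyldimethylsilyl)oxy]-2-methoxy-6-methylbenzoate | COC(=O)c1c(C)cc(O[Si](C)(C)C(C)(C)C)cc1OC | intermediate
21 | 4-hydroxy-2-methoxy-6-methylbenzoic acid | OC(=O)c1c(C)cc(O)cc1OC | intermediate
22 | tert-butyldimethylsilyl 4-[(tert-butyldimethylsilyl)oxy]-2-methoxy-6-methylbenzoate | CC(C)(C)[Si](C)(C)OC(=O)c1c(C)cc(O[Si](C)(C)C(C)(C)C)cc1OC | intermediate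
23 | 4-[(tert-butyldimethylsilyl)oxy]-2-methoxy-6-methylbenzoyl chloride | ClC(=O)c1c(C)cc(O[Si](C)(C)C(C)(C)C)cc1OC | intermediate
24 | 4-[(tert-butyldimethylsilyl)oxy]-2-methoxy-6-methylbenzoyl trifluoromethanesulfonate (not isolated) | COc1cc(O[Si](C)(C)C(C)(C)C)cc(C)c1C(=O)OS(=O)(=O)C(F)(F)F | intermediate
25 | (7R)-7-methyl-6,8-dioxo-3-[(E)-prop-1-enyl]-7,8-dihydro-6H-isochromen-7-yl 4-[(tert-butyldimethylsilyl)oxy]-2-methoxy-6-methylbenzoate | C/C=C/C1=CC2=CC(=O)[C@@](C)(OC(=O)c3c(C)cc(O[Si](C)(C)C(C)(C)C)cc3OC)C(=O)C2=CO1 | intermediate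
26 | (7R)-7-methyl-6,8-dioxo-3-[(E)-prop-1-enyl]-7,8-dihydro-6H-isochromen-7-yl 4-hydroxy-2-methoxy-6-methylbenzoate | C/C=C/C1=CC2=CC(=O)[C@@](C)(OC(=O)c3c(C)cc(O)cc3OC)C(=O)C2=CO1 | target

## Step count and risks

Total step count: 15. Longest linear sequence: 9 steps (1, 2, 3, 4, 6, 7, 8, 14, 15).

**Step 8 (bears the label "Proposed new method:").**
- Several things may go wrong:
  - The carbene may add reversibly at C1 instead of C8.
  - The extended hydroxy-enamine may react through C1 as a homoenolate, or be too stabilised to add at all.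
  - The carbene may attack the diketone and transfer the acetyl group.
  - Facial selectivity at C7 may be poor.
- The fallback uses known chemistry only. It replaces the umpolung by an aldol and oxidation sequence, sets out from 10 and comes back at 17.
- Compound 10 is treated with the lithium acetylide of commercial tert-butyl(but-3-yn-2-yloxy)dimethylsilane. This gives 4-{3-[(tert-butyldimethylsilyl)oxy]but-1-ynyl}-3-(dimethoxymethyl)-6-[(E)-prop-1-enyl]-4H-pyran-4-ol F1.
- Dilute aqueous acid effects Meyer–Schuster rearrangement and acetal hydrolysis to 4-{3-[(tert-butyldimethylsilyl)oxy]-2-oxobutylidene}-6-[(E)-prop-1-enyl]-4H-pyran-3-carbaldehyde F2.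
- C7 is the only enolisable α-position of the C6 ketone. LiN(SiMe3)2 in THF at −78 °C therefore triggers an intramolecular aldol addition of C7 to the non-enolisable C8 formyl group. The product is 7-[(tert-butyldimethylsilyl)oxy]-8-hydroxy-7-methyl-3-[(E)-prop-1-enyl]-7,8-dihydro-6H-isochromen-6-one F3, which cannot dehydrate because C7 is quaternary.
- Dess–Martin oxidation of the C8 alcohol gives racemic 7-[(tert-butyldimethylsilyl)oxy]-7-methyl-3-[(E)-prop-1-enyl]-6H-isochromene-6,8(7H)-dione F4.
- HF·pyridine then gives racemic 7-hydroxy-7-methyl-3-[(E)-prop-1-enyl]-6H-isochromene-6,8(7H)-dione F5.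
- Preparative HPLC on a cellulose-based chiral phase delivers the 7R enantiomer 17.

**Step 7.**
- Water may attack ring carbon C1 of the alkynylpyrylium ion and open ring A faster than it adds to the alkyne.
- Early loss of the ketal may redirect hydration to C5.
- The unmasked keto-aldehyde may degrade on prolonged contact with acid.
- The fallback forms C4a=C5 by an Eschenmoser sulfide contraction. It sets out from 10 (with 11 as partner), comes back at 15, and also bypasses step 6.
- Compound 10 is thionated with Lawesson's reagent in toluene to 3-(dimethoxymethyl)-6-[(E)-prop-1-enyl]-4H-pyran-4-thione F6.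
- Compound 11 is deprotonated with LiN(iPr)2 and brominated with NBS to 1-bromo-3,3-dimethoxybutan-2-one F7.
- S-alkylation of F6 with F7 gives 3-(dimethoxymethyl)-4-[(3,3-dimethoxy-2-oxobutyl)sulfanyl]-6-[(E)-prop-1-enyl]pyrylium bromide F8.
- Et3N and PPh3 then close the episulfide at C4a and remove sulfur to give 15. This compound is purified and hydrolysed briefly with aqueous CF3CO2H to 16, as in the second half of step 7.

**Step 3.**
- The acylketene may dimerise.
- It may be captured by prematurely liberated dimethylamine.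
- It may acylate the carbonyl oxygen of 6 instead of its α-carbon.
- The very electrophilic free aldehyde may suffer ring opening during isolation.
- The fallback replaces the enamine by an enol ether that already carries the acetal. It sets out from 5 and comes back at 10, so that step 4 is no longer needed.
- Compound 5 is heated in toluene with an excess of commercial (E)-1,3,3-trimethoxyprop-1-ene. Acylketene 7 undergoes a hetero-Diels–Alder reaction with the enol ether to give 3-(dimethoxymethyl)-2-methoxy-6-[(E)-prop-1-enyl]-2,3-dihydro-4H-pyran-4-one F9.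
- Catalytic TsOH in dry toluene eliminates the anomeric methanol to give 10.

## Further compounds

F1 | step 8 | 4-{3-[(tert-butyldimethylsilyl)oxy]but-1-ynyl}-3-(dimethoxymethyl)-6-[(E)-prop-1-enyl]-4H-pyran-4-ol | C/C=C/C1=CC(O)(C#CC(C)O[Si](C)(C)C(C)(C)C)C(C(OC)OC)=CO1
F2 | step 8 | 4-{3-[(tert-butyldimethylsilyl)oxy]-2-oxobutylidene}-6-[(E)-prop-1-enyl]-4H-pyran-3-carbaldehyde | C/C=C/C1=C/C(=C/C(=O)C(C)O[Si](C)(C)C(C)(C)C)C(C=O)=CO1
F3 | step 8 | 7-[(tert-butyldimethylsilyl)oxy]-8-hydroxy-7-methyl-3-[(E)-prop-1-enyl]-7,8-dihydro-6H-isochromen-6-one | C/C=C/C1=CC2=CC(=O)C(C)(O[Si](C)(C)C(C)(C)C)C(O)C2=CO1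
F4 | step 8 | racemic 7-[(tert-butyldimethylsilyl)oxy]-7-methyl-3-[(E)-prop-1-enyl]-6H-isochromene-6,8(7H)-dione | C/C=C/C1=CC2=CC(=O)C(C)(O[Si](C)(C)C(C)(C)C)C(=O)C2=CO1
F5 | step 8 | racemic 7-hydroxy-7-methyl-3-[(E)-prop-1-enyl]-6H-isochromene-6,8(7H)-dione | C/C=C/C1=CC2=CC(=O)C(C)(O)C(=O)C2=CO1
F6 | step 7 | 3-(dimethoxymethyl)-6-[(E)-prop-1-enyl]-4H-pyran-4-thione | C/C=C/C1=CC(=S)C(C(OC)OC)=CO1
F7 | step 7 | 1-bromo-3,3-dimethoxybutan-2-one | BrCC(=O)C(C)(OC)OC
F8 | step 7 | 3-(dimethoxymethyl)-4-[(3,3-dimethoxy-2-oxobutyl)sulfanyl]-6-[(E)-prop-1-enyl]pyrylium bromide | C/C=C/c1cc(SCC(=O)C(C)(OC)OC)c(C(OC)OC)c[o+]1.[Br-]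
F9 | step 3 | 3-(dimethoxymethyl)-2-methoxy-6-[(E)-prop-1-enyl]-2,3-dihydro-4H-pyran-4-one | C/C=C/C1=CC(=O)C(C(OC)OC)C(OC)O1
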